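**Strategy**

Both isoflavone units are disconnected at once at their C3–C1′ bonds and O1–C2 bonds, copying the 2,3-aryl shift by which isoflavone synthase makes this skeleton. A twofold thallium(III)-mediated oxidative 1,2-aryl migration of a diaryl-ether-linked bis(2′-hydroxychalcone), followed in the same flask by acid ring closure, should create both 3-aryl-substituted pyranone (C) rings in one operation. The step exploits the para oxygen on each B ring (the C4′ oxygen of the 7-hydroxy unit and the bridging ether oxygen on C4′ of the 8-chloro unit), which makes both aryl groups good migrating groups. The unsymmetrical bis-chalcone arises from one SNAr etherification and two Claisen–Schmidt condensations, staged by a benzylic alcohol that is oxidised between them.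

Key step: step 6

Remark: the target has no stereocentre and no hindered axis, so it is a single achiral compound and the "single enantiomer" is the compound itself; the only stereochemical elements on the way (E-enones, the two sp3 centres of 11) are lost in step 6.

**Route**

Step 1
Reactants: 1 2-chloro-1,3-dimethoxybenzene
Product: 3 1-(3-chloro-2-hydroxy-4-methoxyphenyl)ethanone, via 3-chloro-2,4-dimethoxyacetophenone 2 (not isolated)
Conditions: AcCl (1.2 equiv), AlCl3 (2.5 equiv), CH2Cl2, 0 °C to reflux; aq. HCl work-up
Reagents that add atoms: acetyl chloride, CC(=O)Cl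
Why: Friedel–Crafts acylation should occur at C4 (para to one methoxy group and ortho to the other, C4 and C6 being equivalent), after which the ketone-chelated aluminium should cleave only the flanking methoxy group (chelation-controlled ortho-demethylation) and leave the 4-methoxy group.

Step 2
Reactants: 4 3-hydroxy-4-methoxybenzyl alcohol; 5 4-fluorobenzaldehyde
Product: 6 4-[5-(hydroxymethyl)-2-methoxyphenoxy]benzaldehyde
Conditions: K2CO3 (1.5 equiv), DMF, 120 °C, N2
Reagents that add atoms: none
Why: Nucleophilic aromatic substitution (SNAr): carbonate deprotonates only the phenol, not the benzylic alcohol, and the phenoxide should displace fluoride para to the formyl group by addition–elimination.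

Step 3
Reactants: 6 4-[5-(hydroxymethyl)-2-methoxyphenoxy]benzaldehyde; 3 1-(3-chloro-2-hydroxy-4-methoxyphenyl)ethanone
Product: 7 (E)-1-(3-chloro-2-hydroxy-4-methoxyphenyl)-3-{4-[5-(hydroxymethyl)-2-methoxyphenoxy]phenyl}prop-2-en-1-one
Conditions: KOH (50% aq.), EtOH, rt; then cold dilute HCl
Reagents that add atoms: none
Why: Claisen–Schmidt (crossed aldol) condensation of a non-enolisable aldehyde with the acetophenone enolate, in which E1cB dehydration should give the thermodynamic E-enone while the chelated 2-hydroxyl and the benzylic alcohol stay untouched.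

Step 4
Reactants: 7 (E)-1-(3-chloro-2-hydroxy-4-methoxyphenyl)-3-{4-[5-(hydroxymethyl)-2-methoxyphenoxy]phenyl}prop-2-en-1-one
Product: 8 3-{4-[(E)-3-(3-chloro-2-hydroxy-4-methoxyphenyl)-3-oxoprop-1-en-1-yl]phenoxy}-4-methoxybenzaldehyde
Conditions: activated MnO2 (excess), CH2Cl2, rt
Reagents that add atoms: none
Why: Benzylic alcohol oxidation with activated manganese dioxide should stop at the aldehyde and leave the enone, the hydrogen-bonded phenol and the aryl ethers unchanged.

Step 5
Reactants: 8 3-{4-[(E)-3-(3-chloro-2-hydroxy-4-methoxyphenyl)-3-oxoprop-1-en-1-yl]phenoxy}-4-methoxybenzaldehyde; 9 1-(2-hydroxy-4-methoxyphenyl)ethanone (paeonol)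
Product: 10 (E)-1-(3-chloro-2-hydroxy-4-methoxyphenyl)-3-(4-{5-[(E)-3-(2-hydroxy-4-methoxyphenyl)-3-oxoprop-1-en-1-yl]-2-methoxyphenoxy}phenyl)prop-2-en-1-one
Conditions: 9 (1.05 equiv), KOH (50% aq.), EtOH, rt; then cold dilute HCl
Reagents that add atoms: none
Why: Second Claisen–Schmidt condensation on the newly unmasked non-enolisable aldehyde, in which the first enone, present as its 2′-phenoxide, is a poor Michael acceptor and the new double bond should again form with thermodynamic E geometry.

Step 6
Reactants: 10 (E)-1-(3-chloro-2-hydroxy-4-methoxyphenyl)-3-(4-{5-[(E)-3-(2-hydroxy-4-methoxyphenyl)-3-oxoprop-1-en-1-yl]-2-methoxyphenoxy}phenyl)prop-2-en-1-one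
Product: 12 8-chloro-7-methoxy-3-{4-[2-methoxy-5-(7-methoxy-4-oxo-4H-chromen-3-yl)phenoxy]phenyl}-4H-chromen-4-one, via bis(dimethyl acetal) 11 (not isolated)
Conditions: Tl(NO3)3·3H2O (2.4 equiv), MeOH–CH(OMe)3–CH2Cl2, rt; filter; then 10% aq. HCl, reflux
Reagents that add atoms: none
Why: Each enone should undergo methoxythallation (methanol at the benzylic Cβ, thallium(III) at Cα), after which the para-oxygenated aryl group shifts from Cβ to Cα through a phenonium ion as thallium leaves as Tl(I), and the resulting α-methoxy carbocation is trapped by methanol as the dimethyl acetal 11. The closest known reaction type is the thallium(III) nitrate oxidative rearrangement of 2′-hydroxychalcones to isoflavones, a laboratory copy of the isoflavone-synthase aryl shift, here run on two enones of one molecule. On heating with HCl each acetal ionises to an oxocarbenium ion, which the 2′-hydroxyl captures in a 6-exo-trig closure to a 2-methoxyisoflavanone, and loss of methanol then gives the aromatic pyranone ring; both rings close in this mode. No stereocentre remains, because the two sp3 centres of 11, formed without control, become C3 of the two chromones. The step needs aryl migration to outrun attack of the 2′-hydroxyl on the thallated enone (aurone or flavone formation), which the donor oxygen para to each migrating carbon and the hydrogen-bonded, acyl-deactivated 2′-phenols should secure, and it needs both enones to react, for which a slight excess of oxidant per enone is used. The methoxy groups of 11 come from the solvent and are lost again on ring closure, so the product holds no reagent atom.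

Step 7
Reactants: 12 8-chloro-7-methoxy-3-{4-[2-methoxy-5-(7-methoxy-4-oxo-4H-chromen-3-yl)phenoxy]phenyl}-4H-chromen-4-one
Product: 13 8-chloro-7-hydroxy-3-{4-[2-hydroxy-5-(7-hydroxy-4-oxo-4H-chromen-3-yl)phenoxy]phenyl}-4H-chromen-4-one (bisoflavolin K)
Conditions: BBr3 (10 equiv), CH2Cl2, −78 °C to rt; then MeOH, H2O
Reagents that add atoms: none
Why: Lewis-acid ether cleavage with boron tribromide should remove all three methyl groups by bromide attack on the boron-activated O–CH3 carbon, whereas the diaryl ether (no carbon open to SN2), the aryl chloride and the chromones are inert, the excess reagent allowing for coordination to the two carbonyl groups.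

**Compound list**

1 | 2-chloro-1,3-dimethoxybenzene | COc1cccc(OC)c1Cl | starting material
2 | 1-(3-chloro-2,4-dimethoxyphenyl)ethanone (3-chloro-2,4-dimethoxyacetophenone) | COc1ccc(C(C)=O)c(OC)c1Cl | intermediate
3 | 1-(3-chloro-2-hydroxy-4-methoxyphenyl)ethanone | COc1ccc(C(C)=O)c(O)c1Cl | intermediate
4 | 3-hydroxy-4-methoxybenzyl alcohol | COc1ccc(CO)cc1O | starting material
5 | 4-fluorobenzaldehyde | O=Cc1ccc(F)cc1 | starting material
6 | 4-[5-(hydroxymethyl)-2-methoxyphenoxy]benzaldehyde | COc1ccc(CO)cc1Oc1ccc(C=O)cc1 | intermediate
7 | (E)-1-(3-chloro-2-hydroxy-4-methoxyphenyl)-3-{4-[5-(hydroxymethyl)-2-methoxyphenoxy]phenyl}prop-2-en-1-one | COc1ccc(CO)cc1Oc1ccc(/C=C/C(=O)c2ccc(OC)c(Cl)c2O)cc1 | intermediate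
8 | 3-{4-[(E)-3-(3-chloro-2-hydroxy-4-methoxyphenyl)-3-oxoprop-1-en-1-yl]phenoxy}-4-methoxybenzaldehyde | COc1ccc(C=O)cc1Oc1ccc(/C=C/C(=O)c2ccc(OC)c(Cl)c2O)cc1 | intermediate
9 | 1-(2-hydroxy-4-methoxyphenyl)ethanone (paeonol) | CC(=O)c1ccc(OC)cc1O | starting material
10 | (E)-1-(3-chloro-2-hydroxy-4-methoxyphenyl)-3-(4-{5-[(E)-3-(2-hydroxy-4-methoxyphenyl)-3-oxoprop-1-en-1-yl]-2-methoxyphenoxy}phenyl)prop-2-en-1-one (bis-chalcone) | COc1ccc(/C=C/C(=O)c2ccc(OC)cc2O)cc1Oc1ccc(/C=C/C(=O)c2ccc(OC)c(Cl)c2O)cc1 | intermediate
11 | bis(dimethyl acetal): 1-(3-chloro-2-hydroxy-4-methoxyphenyl)-2-(4-{5-[1-(2-hydroxy-4-methoxyphenyl)-3,3-dimethoxy-1-oxopropan-2-yl]-2-methoxyphenoxy}phenyl)-3,3-dimethoxypropan-1-one (mixture of stereoisomers) | COc1ccc(C(C(OC)OC)C(=O)c2ccc(OC)cc2O)cc1Oc1ccc(C(C(OC)OC)C(=O)c2ccc(OC)c(Cl)c2O)cc1 | intermediate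
12 | 8-chloro-7-methoxy-3-{4-[2-methoxy-5-(7-methoxy-4-oxo-4H-chromen-3-yl)phenoxy]phenyl}-4H-chromen-4-one | COc1ccc(-c2coc3cc(OC)ccc3c2=O)cc1Oc1ccc(-c2coc3c(Cl)c(OC)ccc3c2=O)cc1 | intermediate
13 | 8-chloro-7-hydroxy-3-{4-[2-hydroxy-5-(7-hydroxy-4-oxo-4H-chromen-3-yl)phenoxy]phenyl}-4H-chromen-4-one (bisoflavolin K) | O=c1c(-c2ccc(O)c(Oc3ccc(-c4coc5c(Cl)c(O)ccc5c4=O)cc3)c2)coc2cc(O)ccc12 | target

**Step count and risks**

Total step count: 7. Longest linear sequence: 6 (steps 2 to 7 from 4 and 5; the branch through step 1 is equally long).

Steps most likely to fail: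

1. Step 6. The 2′-hydroxyl may cyclise onto its thallated enone faster than the aryl group migrates (aurone or flavone formation), the second enone may react incompletely once the first has rearranged, or the electron-rich rings may be oxidised. The fallback sets out from 10 and comes back at 12. It closes the rings first and migrates the aryl groups afterwards, without thallium and without a free phenol in the oxidation. Bis-chalcone 10 would be isomerised by oxa-Michael ring closure (NaOAc, EtOH, reflux, with recycling of unchanged chalcone) to the bis-flavanone 8-chloro-7-methoxy-2-{4-[2-methoxy-5-(7-methoxy-4-oxochroman-2-yl)phenoxy]phenyl}chroman-4-one F1. This would then be treated with [hydroxy(tosyloxy)iodo]benzene in MeOH–CH(OMe)3, where α-iodination of each enol ether, 2,3-aryl shift with loss of iodobenzene, and loss of a proton should give 12 directly.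

2. Step 5. The ketone enolate may add in Michael fashion to the enone already present, or hydroxide may cause chalcone–flavanone isomerisation and retro-aldol scrambling of the first enone. The fallback sets out from 9 (used together with 8) and comes back at 10. It replaces the aldol condensation by a Wittig olefination under neutral conditions. Paeonol 9 would be α-brominated (CuBr2, EtOAc–CHCl3, reflux) to 2-bromo-1-(2-hydroxy-4-methoxyphenyl)ethanone F2. This would be converted with PPh3 in toluene into [2-(2-hydroxy-4-methoxyphenyl)-2-oxoethyl]triphenylphosphonium bromide F3 and then with aq. Na2CO3 into the stabilised ylide 1-(2-hydroxy-4-methoxyphenyl)-2-(triphenyl-λ5-phosphanylidene)ethanone F4. Heating F4 with aldehyde 8 in toluene should give the E-enone of 10.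

3. Step 1. The ether cleavage may stop short, go on to the 4-methoxy group, or start before acylation, so that mixtures of phenols result. The fallback sets out from 1 and comes back at 3. It acylates a free resorcinol and then methylates selectively, instead of acylating and demethylating selectively. Compound 1 would be fully demethylated (BBr3, CH2Cl2) to 2-chlororesorcinol F5, which is also an article of commerce, so this stage can be skipped. C-Acylation (AcOH, BF3·OEt2, 90 °C; C4 and C6 equivalent) should then give 1-(3-chloro-2,4-dihydroxyphenyl)ethanone F6. Methylation with MeI (1.05 equiv) and K2CO3 in acetone should take place at the free 4-hydroxyl only, the 2-hydroxyl being hydrogen-bonded to the ketone, to give 3.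

Further compounds
F1 | step 6 | 8-chloro-7-methoxy-2-{4-[2-methoxy-5-(7-methoxy-4-oxochroman-2-yl)phenoxy]phenyl}chroman-4-one (mixture of stereoisomers) | COc1ccc(C2CC(=O)c3ccc(OC)cc3O2)cc1Oc1ccc(C2CC(=O)c3ccc(OC)c(Cl)c3O2)cc1
F2 | step 5 | 2-bromo-1-(2-hydroxy-4-methoxyphenyl)ethanone | COc1ccc(C(=O)CBr)c(O)c1
F3 | step 5 | [2-(2-hydroxy-4-methoxyphenyl)-2-oxoethyl]triphenylphosphonium bromide | COc1ccc(C(=O)C[P+](c2ccccc2)(c2ccccc2)c2ccccc2)c(O)c1.[Br-]
F4 | step 5 | 1-(2-hydroxy-4-methoxyphenyl)-2-(triphenyl-λ5-phosphanylidene)ethanone | COc1ccc(C(=O)C=P(c2ccccc2)(c2ccccc2)c2ccccc2)c(O)c1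
F5 | step 1 | 2-chlororesorcinol | Oc1cccc(O)c1Cl
F6 | step 1 | 1-(3-chloro-2,4-dihydroxyphenyl)ethanone | CC(=O)c1ccc(O)c(Cl)c1O
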